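**Plan**

- Cuts, in retro order (C1′ = ring CH carrying the CH2–core arm, C2′ = C(OH)CH3, C3′ and C4′ = the two ring CH2, C5′ = CH–isopropenyl): (i) CH3–C2′; (ii) exocyclic CH2–core C4; (iii) ring bonds C2′–C3′ and C4′–C5′ together, which releases C3′H2–C4′H2 as phenyl vinyl sulfone; (iv) prenyl–C6 and acyl–aryl bonds of the core.
- Enabling feature: in the cyclopentane an oxygen-bearing carbon (C2′) and an allylic methine carrying isopropenyl (C5′) sit 1,3 across C1′ and are bridged by an unsubstituted CH2–CH2. C2′ is the retron of an α-hydroxyalkyl radical, C5′ that of radical addition–β-fragmentation at an allyl sulfone, and CH2–CH2 that of a vinyl sulfone.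
- Forward: the six-membered core is made first in a two-step branch (acylation, dearomatising prenylation). Separately, (R)-malate and methacrolein give an open-chain α-hydroxy acid; the radical [3+2] step closes the cyclopentane; this is trimmed to a Mannich base, joined to the core, and methylated last.
- Stereochemistry: acyl centre from (S)-2-methylbutanoyl chloride; core C6 by ligand-controlled palladium allylation; C5′ relayed from (R)-malate (Fráter–Seebach aldol, then allylic-strain-controlled 5-exo closure); C1′ thermodynamic next to the ketone; C2′ by methyl addition anti to the C1′ arm.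
- Helpers: PhSO2 on the two-carbon unit (removed in step 6) and the malate-derived CO2Me on C1′ (stereochemical relay and regiocontrol; lost as CO2 in step 8).

Key step: step 5

Assumption: the target is treated as the enolised triketone tautomer drawn in its SMILES, and 1, 2, 4, 6, 7 and 11 are taken as commercial.

Step 1
Reactants: 1 2,4,6-trihydroxytoluene; 2 (2S)-2-methylbutanoyl chloride
Product: 3 (2S)-2-methyl-1-(2,4,6-trihydroxy-3-methylphenyl)butan-1-one
Conditions: AlCl3 (4 equiv), PhNO2–CH2Cl2, 0 °C to rt; cold 1 M HCl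
Reagents that add atoms: none
Why: Friedel–Crafts acylation of the electron-rich arene at one of its two equivalent free ring carbons; the stereocentre of 2 is carried through (low temperature to limit enolisation) and no new stereocentre forms.

Step 2
Reactants: 3 (2S)-2-methyl-1-(2,4,6-trihydroxy-3-methylphenyl)butan-1-one; 4 3-methylbut-2-en-1-yl acetate (prenyl acetate)
Product: 5 (6R)-3,5-dihydroxy-6-methyl-2-[(2S)-2-methylbutanoyl]-6-(3-methylbut-2-en-1-yl)cyclohexa-2,4-dien-1-one
Conditions: Pd2(dba)3·CHCl3 (2.5 mol%), DACH-phenyl Trost ligand (7.5 mol%, using the enantiomer that gives 6R), Et3N (1.2 equiv), THF, 0 °C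
Reagents that add atoms: none
Why: Palladium-catalysed asymmetric allylic alkylation with dearomatisation (Tsuji–Trost type): the phloroglucinolate attacks the unsubstituted terminus of the prenyl π-allyl complex through the methyl-bearing ring carbon (the already alkylated, most electron-rich carbon, as in known geminal dialkylations of acylphloroglucinols), and the chiral ligand pocket selects the ring face to set the (6R) quaternary centre.

Step 3
Reactants: 6 dimethyl (2R)-2-hydroxybutanedioate (dimethyl (R)-malate); 7 2-methylprop-2-enal (methacrolein)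
Product: 9 methyl (2RS,3R,4R)-4-hydroxy-5-oxo-2-(prop-1-en-2-yl)oxolane-3-carboxylate, via aldol diester 8 (not isolated)
Conditions: LDA (2.2 equiv), THF, −78 °C; 7, −78 °C; AcOH; then TsOH·H2O (5 mol%), CH2Cl2, rt
Reagents that add atoms: none
Why: Fráter–Seebach aldol of the malate dianion: the aldehyde adds to the chelated lithium enolate on the face anti to the C2 oxygen, which sets the ester-bearing stereocentre, and the new hydroxyl closes the five-membered lactone on the neighbouring ester; the allylic carbinol centre is left uncontrolled because step 4 destroys it.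

Step 4
Reactants: 9 methyl (2RS,3R,4R)-4-hydroxy-5-oxo-2-(prop-1-en-2-yl)oxolane-3-carboxylate
Product: 10 (2R,3S,4E)-6-(benzenesulfonyl)-2-hydroxy-3-(methoxycarbonyl)-5-methylhex-4-enoic acid
Conditions: PhSO2Na (1.5 equiv), Pd(PPh3)4 (5 mol%), THF–MeOH, 50 °C; then 1 M HCl
Reagents that add atoms: sodium benzenesulfinate, [Na+].[O-]S(=O)c1ccccc1
Why: Tsuji–Trost allylic substitution: zerovalent palladium ionises the allylic lactone C–O bond and sulfinate attacks the CH2 terminus of the 2-methylallyl complex, which opens the ring to the trisubstituted allyl sulfone and frees the α-hydroxy acid; no stereocentre is set and the malate-derived centres are untouched (an E/Z mixture would serve equally).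

Step 5
Reactants: 10 (2R,3S,4E)-6-(benzenesulfonyl)-2-hydroxy-3-(methoxycarbonyl)-5-methylhex-4-enoic acid; 11 (ethenesulfonyl)benzene (phenyl vinyl sulfone, 2 equiv)
Product: 12 methyl (1S,2RS,4RS,5R)-4-(benzenesulfonyl)-2-hydroxy-5-(prop-1-en-2-yl)cyclopentane-1-carboxylate
Conditions: [Ir{dF(CF3)ppy}2(dtbbpy)]PF6 (1 mol%), K2HPO4 (1.2 equiv), degassed DMSO, blue LEDs (450 nm), 25 °C
Reagents that add atoms: none
Why: Proposed new method: the photoexcited trivalent-iridium complex oxidises the carboxylate of 10, and loss of CO2 gives a nucleophilic α-hydroxyalkyl radical at the future carbinol carbon that adds to the CH2 terminus of 11 (first new bond); the electrophilic α-sulfonyl radical then attacks the internal CH of the allyl-sulfone alkene (second new bond), and the tertiary β-sulfonyl radical expels PhSO2•, which unveils the isopropenyl group and is reduced to sulfinate by divalent iridium in a redox-neutral cycle. The closest known reaction types are the photoredox decarboxylative Giese addition of α-oxy acids to vinyl sulfones and radical allylation by addition–β-fragmentation of allyl sulfones; their union into a [3+2] annulation is the untested part. The one ring closed, the cyclopentane, forms in the 5-exo-trig mode, favoured over 6-endo because attack is at the less substituted alkene carbon. The new stereocentre C5 (isopropenyl) is controlled by the ester-bearing carbon C1: allylic 1,3-strain with the alkene substituent cis to C1 holds the C1–H bond in the alkene plane, so the tethered radical attacks the face that places isopropenyl trans to CO2Me, whereas the carbinol (C2) and sulfonyl-bearing (C4) centres form as mixtures that steps 6 and 7 erase. The step needs intermolecular addition to outrun 3-exo closure of the first radical onto the allyl sulfone, and cyclisation to outrun reduction of the α-sulfonyl radical; the excess of the highly reactive acceptor 11 and the very low stationary concentration of divalent iridium should secure both.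

Step 6
Reactants: 12 methyl (1S,2RS,4RS,5R)-4-(benzenesulfonyl)-2-hydroxy-5-(prop-1-en-2-yl)cyclopentane-1-carboxylate
Product: 13 methyl (1S,2RS,5R)-2-hydroxy-5-(prop-1-en-2-yl)cyclopentane-1-carboxylate
Conditions: Mg turnings (10 equiv), MeOH, 50 °C
Reagents that add atoms: none
Why: Reductive desulfonylation by electron transfer from magnesium in methanol (known for alkyl phenyl sulfones) removes the activating group of the two-carbon unit; ester, hydroxyl and the isolated alkene are inert and no stereocentre is set.

Step 7
Reactants: 13 methyl (1S,2RS,5R)-2-hydroxy-5-(prop-1-en-2-yl)cyclopentane-1-carboxylate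
Product: 14 methyl (1S,5R)-2-oxo-5-(prop-1-en-2-yl)cyclopentane-1-carboxylate
Conditions: Dess–Martin periodinane (1.3 equiv), CH2Cl2, 0 °C to rt
Reagents that add atoms: none
Why: Dess–Martin oxidation of the secondary alcohol; both carbinol epimers converge on one β-keto ester, whose ester-bearing carbon is now epimerisable and rests trans to isopropenyl.

Step 8
Reactants: 14 methyl (1S,5R)-2-oxo-5-(prop-1-en-2-yl)cyclopentane-1-carboxylate
Product: 16 (2R,3R)-2-[(dimethylamino)methyl]-3-(prop-1-en-2-yl)cyclopentan-1-one, via keto acid 15 (not isolated)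
Conditions: LiOH·H2O (1.05 equiv), THF–H2O, 0 °C; then Me2NH·HCl (1.2 equiv), 37% aq. CH2O (1.2 equiv), 25 °C
Reagents that add atoms: formaldehyde, C=O; dimethylamine hydrochloride, CNC.Cl
Why: Saponification followed by decarboxylative Mannich reaction of the β-keto acid: the carboxyl group marks the one α-carbon that is aminomethylated and then leaves as CO2, and the new α-centre is epimerisable and rests trans to isopropenyl.

Step 9
Reactants: 16 (2R,3R)-2-[(dimethylamino)methyl]-3-(prop-1-en-2-yl)cyclopentan-1-one; 5 (6R)-3,5-dihydroxy-6-methyl-2-[(2S)-2-methylbutanoyl]-6-(3-methylbut-2-en-1-yl)cyclohexa-2,4-dien-1-one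
Product: 18 (6R)-3,5-dihydroxy-6-methyl-2-[(2S)-2-methylbutanoyl]-6-(3-methylbut-2-en-1-yl)-4-{[(1S,5R)-2-oxo-5-(prop-1-en-2-yl)cyclopentyl]methyl}cyclohexa-2,4-dien-1-one, via enone 17 (not isolated)
Conditions: toluene, 80 °C
Reagents that add atoms: none
Why: Mannich-base alkylation: the acidic triketone 5 protonates the amine, thermal loss of dimethylamine gives the exo-methylene ketone 17 in low stationary concentration (which limits its isomerisation to the endocyclic enone), and 5 adds through its free ring carbon C4 in a Michael reaction; the α-stereocentre is set under thermodynamic control trans to isopropenyl.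

Step 10
Reactants: 18 (6R)-3,5-dihydroxy-6-methyl-2-[(2S)-2-methylbutanoyl]-6-(3-methylbut-2-en-1-yl)-4-{[(1S,5R)-2-oxo-5-(prop-1-en-2-yl)cyclopentyl]methyl}cyclohexa-2,4-dien-1-one
Product: 19 (6R)-3,5-dihydroxy-4-{[(1S,2R,5R)-2-hydroxy-2-methyl-5-(prop-1-en-2-yl)cyclopentyl]methyl}-6-methyl-2-[(2S)-2-methylbutanoyl]-6-(3-methylbut-2-en-1-yl)cyclohexa-2,4-dien-1-one
Conditions: CeCl3 (5 equiv), MeMgBr (5 equiv), THF, −78 to −40 °C; then pH 6 aqueous buffer
Reagents that add atoms: methylmagnesium bromide, C[Mg]Br
Why: Organocerium (Imamoto) 1,2-addition to the enolisable cyclopentanone: the weakly basic reagent attacks the carbonyl face anti to the adjacent CH2–core arm, which gives the tertiary alcohol with OH cis and CH3 trans to that arm, while the triketone is masked as its enolate (a cyclic hemiketal form of 18 opens on deprotonation).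

**Compound list**

1 | 2,4,6-trihydroxytoluene | Cc1c(O)cc(O)cc1O | starting material
2 | (2S)-2-methylbutanoyl chloride | CC[C@H](C)C(Cl)=O | starting material
3 | (2S)-2-methyl-1-(2,4,6-trihydroxy-3-methylphenyl)butan-1-one | CC[C@H](C)C(=O)c1c(O)cc(O)c(C)c1O | intermediate
4 | 3-methylbut-2-en-1-yl acetate (prenyl acetate) | CC(C)=CCOC(C)=O | starting material
5 | (6R)-3,5-dihydroxy-6-methyl-2-[(2S)-2-methylbutanoyl]-6-(3-methylbut-2-en-1-yl)cyclohexa-2,4-dien-1-one | C1=C(O)[C@@](C)(CC=C(C)C)C(=O)C(C(=O)[C@@H](C)CC)=C1O | intermediate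
6 | dimethyl (2R)-2-hydroxybutanedioate (dimethyl (R)-malate) | COC(=O)C[C@@H](O)C(=O)OC | starting material
7 | 2-methylprop-2-enal (methacrolein) | CC(=C)C=O | starting material
8 | dimethyl (2R,3S)-2-hydroxy-3-[(1RS)-1-hydroxy-2-methylprop-2-en-1-yl]butanedioate | COC(=O)[C@H](O)[C@H](C(O)C(C)=C)C(=O)OC | intermediate
9 | methyl (2RS,3R,4R)-4-hydroxy-5-oxo-2-(prop-1-en-2-yl)oxolane-3-carboxylate | O=C1[C@H](O)[C@@H](C(=O)OC)C(C(C)=C)O1 | intermediate
10 | (2R,3S,4E)-6-(benzenesulfonyl)-2-hydroxy-3-(methoxycarbonyl)-5-methylhex-4-enoic acid | OC(=O)[C@H](O)[C@H](/C=C(\C)CS(=O)(=O)c1ccccc1)C(=O)OC | intermediate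
11 | (ethenesulfonyl)benzene (phenyl vinyl sulfone) | C=CS(=O)(=O)c1ccccc1 | starting material
12 | methyl (1S,2RS,4RS,5R)-4-(benzenesulfonyl)-2-hydroxy-5-(prop-1-en-2-yl)cyclopentane-1-carboxylate | C=C(C)[C@@H]1C(S(=O)(=O)c2ccccc2)CC(O)[C@H]1C(=O)OC | intermediate
13 | methyl (1S,2RS,5R)-2-hydroxy-5-(prop-1-en-2-yl)cyclopentane-1-carboxylate | C=C(C)[C@@H]1CCC(O)[C@H]1C(=O)OC | intermediate
14 | methyl (1S,5R)-2-oxo-5-(prop-1-en-2-yl)cyclopentane-1-carboxylate | C=C(C)[C@@H]1CCC(=O)[C@H]1C(=O)OC | intermediate
15 | (1S,5R)-2-oxo-5-(prop-1-en-2-yl)cyclopentane-1-carboxylic acid | C=C(C)[C@@H]1CCC(=O)[C@H]1C(=O)O | intermediate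
16 | (2R,3R)-2-[(dimethylamino)methyl]-3-(prop-1-en-2-yl)cyclopentan-1-one | C=C(C)[C@@H]1CCC(=O)[C@H]1CN(C)C | intermediate
17 | (3S)-2-methylidene-3-(prop-1-en-2-yl)cyclopentan-1-one | C=C(C)[C@@H]1CCC(=O)C1=C | intermediate
18 | (6R)-3,5-dihydroxy-6-methyl-2-[(2S)-2-methylbutanoyl]-6-(3-methylbut-2-en-1-yl)-4-{[(1S,5R)-2-oxo-5-(prop-1-en-2-yl)cyclopentyl]methyl}cyclohexa-2,4-dien-1-one | C=C(C)[C@@H]1CCC(=O)[C@H]1CC1=C(O)[C@@](C)(CC=C(C)C)C(=O)C(C(=O)[C@@H](C)CC)=C1O | intermediate
19 | (6R)-3,5-dihydroxy-4-{[(1S,2R,5R)-2-hydroxy-2-methyl-5-(prop-1-en-2-yl)cyclopentyl]methyl}-6-methyl-2-[(2S)-2-methylbutanoyl]-6-(3-methylbut-2-en-1-yl)cyclohexa-2,4-dien-1-one | C=C(C)[C@@H]1CC[C@@](C)(O)[C@H]1CC1=C(O)[C@@](C)(CC=C(C)C)C(=O)C(C(=O)[C@@H](C)CC)=C1O | target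

**Step count and risks**

Total steps: 10. Longest linear sequence: 8 (steps 3 to 10, from 6); the core branch (steps 1 and 2) joins at step 9.

Steps most likely to fail:

1. Step 5 (Proposed new method). The α-sulfonyl radical may be reduced and protonated before it cyclises, which would leave an open-chain Giese adduct, or the ring closure may show poor facial selectivity. Fallback with known chemistry, from 10 back to 13: 10 is added under the same photoredox conditions to 1,1-bis(phenylsulfonyl)ethylene in a known decarboxylative Giese addition, where the bis-sulfonyl radical is reduced and protonated, to give methyl (2S,3E)-5-(benzenesulfonyl)-2-[(1RS)-3,3-bis(benzenesulfonyl)-1-hydroxypropyl]-4-methylpent-3-enoate F1. A zerovalent-palladium-catalysed intramolecular Tsuji–Trost alkylation (Pd(PPh3)4, DBU, THF, 60 °C), with the allyl sulfone as π-allyl precursor and the bis(sulfonyl)methine as soft nucleophile, closes the ring at the internal allyl terminus to give methyl (1S,2RS,5R)-4,4-bis(benzenesulfonyl)-2-hydroxy-5-(prop-1-en-2-yl)cyclopentane-1-carboxylate F2. Mg in MeOH then removes both sulfonyl groups and returns the route at 13.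

2. Step 2. The allyl-palladium may be attacked by the unsubstituted ring carbon, or with poor facial selectivity; the sense of induction of the ligand also has to be confirmed (the enantiomer that gives 5 is chosen by trial). Fallback, from 3 back to 5: the classical uncatalysed dearomatising alkylation (prenyl bromide, NaOMe, MeOH, 0 °C) should give 5 together with its epimer (6S)-3,5-dihydroxy-6-methyl-2-[(2S)-2-methylbutanoyl]-6-(3-methylbut-2-en-1-yl)cyclohexa-2,4-dien-1-one F3. The two are diastereomers because of the fixed (S)-acyl centre and are separated by preparative chromatography or by crystallisation of their salts with (R)-1-phenylethylamine.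

3. Step 10. Deprotonation α to the ketone may be followed by retro-Michael loss of the triketone, or the facial selectivity of methyl addition may be poor. Fallback, from 16 and 3 back to 19: 16 is heated with the aromatic ketone 3 instead of 5 to give (2S)-2-methyl-1-[2,4,6-trihydroxy-3-methyl-5-{[(1S,5R)-2-oxo-5-(prop-1-en-2-yl)cyclopentyl]methyl}phenyl]butan-1-one F4, from which the aryl group cannot be lost by retro-Michael cleavage. MeMgBr/CeCl3 then gives (2S)-1-[2,4,6-trihydroxy-3-{[(1S,2R,5R)-2-hydroxy-2-methyl-5-(prop-1-en-2-yl)cyclopentyl]methyl}-5-methylphenyl]-2-methylbutan-1-one F5. The palladium-catalysed asymmetric dearomatising prenylation of step 2 (4, Pd2(dba)3·CHCl3, Trost ligand in whichever enantiomer leads to 6R, Et3N) is run last, at the less hindered methyl-bearing ring carbon, and gives 19.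

**Further compounds**

F1 | step 5 | methyl (2S,3E)-5-(benzenesulfonyl)-2-[(1RS)-3,3-bis(benzenesulfonyl)-1-hydroxypropyl]-4-methylpent-3-enoate | COC(=O)[C@@H](/C=C(\C)CS(=O)(=O)c1ccccc1)C(O)CC(S(=O)(=O)c1ccccc1)S(=O)(=O)c1ccccc1
F2 | step 5 | methyl (1S,2RS,5R)-4,4-bis(benzenesulfonyl)-2-hydroxy-5-(prop-1-en-2-yl)cyclopentane-1-carboxylate | C=C(C)[C@@H]1C(S(=O)(=O)c2ccccc2)(S(=O)(=O)c2ccccc2)CC(O)[C@H]1C(=O)OC
F3 | step 2 | (6S)-3,5-dihydroxy-6-methyl-2-[(2S)-2-methylbutanoyl]-6-(3-methylbut-2-en-1-yl)cyclohexa-2,4-dien-1-one | C1=C(O)[C@](C)(CC=C(C)C)C(=O)C(C(=O)[C@@H](C)CC)=C1O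
F4 | step 10 | (2S)-2-methyl-1-[2,4,6-trihydroxy-3-methyl-5-{[(1S,5R)-2-oxo-5-(prop-1-en-2-yl)cyclopentyl]methyl}phenyl]butan-1-one | C=C(C)[C@@H]1CCC(=O)[C@H]1Cc1c(O)c(C)c(O)c(C(=O)[C@@H](C)CC)c1O
F5 | step 10 | (2S)-1-[2,4,6-trihydroxy-3-{[(1S,2R,5R)-2-hydroxy-2-methyl-5-(prop-1-en-2-yl)cyclopentyl]methyl}-5-methylphenyl]-2-methylbutan-1-one | C=C(C)[C@@H]1CC[C@@](C)(O)[C@H]1Cc1c(O)c(C)c(O)c(C(=O)[C@@H](C)CC)c1O
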